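(All runs are calculated for substances that don't exist, noise included.)

Early times gave me a better comparison than rates: a clock. For a rate k[free catalyst][starting material][partner], I integrated the balance of partner, the limiting reagent of the blue run (0.800 M against 1.00 M of starting material). With charges s and p and target made x, the clock is Θ = ln[p(s−x)/(s(p−x))]/(s−p), the time integral of k[free catalyst].

| flask | starting material | partner | free catalyst | target | time |
|---|---|---|---|---|---|
| blue | 1.00 M | 0.800 M | 0.0500 M |  |  |
| teal | 3.00 M | 0.800 M | 0.0500 M |  |  |
| grey | 1.00 M | 0.800 M | 0.0750 M |  |  |
| ochre | 1.00 M | 2.40 M | 0.0500 M |  |  |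
| amber | 1.00 M | 0.800 M | 0.0500 M | 0.500 M | 8.1 min |

| run | time / min | [target] / M |
|---|---|---|
| blue run | 0.36 | 0.074 |
| blue run | 1.1 | 0.177 |
| blue run | 2.1 | 0.260 |
| blue run | 3.3 | 0.323 |
| blue run | 4.7 | 0.358 |
| blue run | 6.3 | 0.392 |
| blue run | 8.1 | 0.411 |
| teal run | 0.36 | 0.204 |
| teal run | 1.1 | 0.424 |
| teal run | 2.1 | 0.564 |
| teal run | 3.3 | 0.645 |
| teal run | 4.7 | 0.675 |
| teal run | 6.3 | 0.700 |
| teal run | 8.1 | 0.705 |
| grey run | 0.36 | 0.106 |
| grey run | 1.1 | 0.238 |
| grey run | 2.1 | 0.345 |
| grey run | 3.3 | 0.417 |
| grey run | 4.7 | 0.449 |
| grey run | 6.3 | 0.476 |
| grey run | 8.1 | 0.491 |
| ochre run | 0.36 | 0.201 |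
| ochre run | 1.1 | 0.425 |
| ochre run | 2.1 | 0.564 |
| ochre run | 3.3 | 0.611 |
| ochre run | 4.7 | 0.625 |
| ochre run | 6.3 | 0.613 |
| ochre run | 8.1 | 0.574 |

(scatter of a reading: 0.005 M)

- Overall: starting material + partner -> target, with free catalyst as catalyst.
- Constant volume, constant temperature.
- "The second partner" is partner.
- An order is taken over about fifteen percent of the charge, up and down.
- A share of target counts the target that was charged too.

* order of the initial rate in [starting material], near the charge of the blue run, the rate being that where two percent of its starting material are target (one fixed amount of target, the same in the runs compared)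
* order of the initial rate in [free catalyst], near the charge of the blue run, the rate being that where two percent of its starting material are target
* target in the amber run at 8.1 min, as a share of the starting material charged

At 1.1 min there were two ways to read it. The blue run gave 0.276 /M and the teal run 0.274 /M, although the teal run held 0.424 M of target against 0.177 M. So I trusted first order in starting material, with target not slowing the clock. The grey run read 0.407 /M, 1.47 times the blue reading, for 1.50 times the catalyst. For a quarter of the starting material made, the clock must show the quarter reading 0.435 /M.

At 8.1 min the two ways parted: the blue run read 0.959 /M, the teal run less, 0.847 /M. The ochre run showed what cheats: its clock went from 0.485 /M at 4.7 min down to 0.414 /M at 8.1 min. A clock cannot run back, so the late balance omitted a loss of target.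

I wrote that loss as κ[target][partner]. The ochre run's late fall, taken by itself, gives a low estimate, κ = 0.0202 /M/min. Adding the formation still running, with the blue clock's late speed and all unconverted starting material counted, gives a high estimate of 0.0505 /M/min.

The amber run has the blue charge plus 0.500 M of target, so I took it as the blue run plus that charged target, decaying first order in target with the coefficient κ[partner], which changes with time as partner is used. The blue readings give a partner-time integral of 4.01 M·min. My reckoning for the amber run was therefore 81.9 % to 87.2 %.

The forecast gave orders of 1 in starting material and 1 in free catalyst, and 79 % for the amber run, within 72 % to 86 %, on the ground that “target is slowly lost to partner”. Its central value stood lower than my range.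

The amber run gave 82.6 %, with orders of 1.0 and 1.0.

    free catalyst + starting material + partner → target + free catalyst (5.706 /M²/min)
    free catalyst → spent catalyst (0.1830 /min)
    target + partner → side product (0.04440 /M/min)

The fit with these steps left a residual of 0.77 in units of the scatter. The grey run, with 1.50 times the catalyst, needed the quarter reading 0.435 /M on its own clock, which is 0.290 /M on the blue clock. Between the blue readings at 1.1 min and 2.1 min that falls at 1.17 min, and the grey run's quarter time is 1.16 min.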